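The pyrrole ring is disconnected at C2–C3 together with the C2–Br bond. The unit N1–C2(Br)–C3(Br), fused through C3a/C7a to the 6-bromobenzene ring, is read as an isocyanide carbon (C2) next to a benzylic CBr2 carbon (C3). The open-chain isomer 4-bromo-1-(dibromomethyl)-2-isocyanobenzene therefore contains all the atoms of the target. In one base-mediated operation the CHBr2 group is deprotonated, C3 attacks C2 to close the five-membered ring, and one bromine passes from C3 to C2, with the aromatic indolide as the sink. The precursor comes in three conventional steps from 5-bromo-2-methylaniline.

Key step: step 4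

Remark: 2,3,6-tribromo-1H-indole is planar and has no stereocentre, so no enantiomer question arises and no stereocontrol is needed.

Step 1
Reactants: 1 5-bromo-2-methylaniline; 2 formic acid
Product: 3 N-(5-bromo-2-methylphenyl)formamide
Conditions: HCO2H (3 equiv), toluene, reflux, Dean–Stark
Reagents that add atoms: formic acid, OC=O
Why: Thermal N-formylation of an aniline with formic acid under azeotropic removal of water is reliable even for an ortho-substituted aniline and leaves the aryl bromide and the methyl group untouched.

Step 2
Reactants: 3 N-(5-bromo-2-methylphenyl)formamide; 4 N-bromosuccinimide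
Product: 5 N-[5-bromo-2-(dibromomethyl)phenyl]formamide
Conditions: NBS (2.3 equiv), 450 nm LEDs, PhCF3, 40–60 °C
Reagents that add atoms: N-bromosuccinimide, O=C1CCC(=O)N1Br
Why: In this Wohl–Ziegler radical bromination the bromine atom abstracts only the benzylic hydrogens, a third bromination is blocked sterically, and the non-polar medium, low Br2 level and moderate temperature should suppress ionic ring or N-bromination of the ring-deactivated formanilide and closure of the formamide oxygen onto the new benzylic bromide.

Step 3
Reactants: 5 N-[5-bromo-2-(dibromomethyl)phenyl]formamide
Product: 6 4-bromo-1-(dibromomethyl)-2-isocyanobenzene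
Conditions: POCl3 (1.2 equiv), Et3N (4 equiv), CH2Cl2, −30 → 0 °C; cold aq. Na2CO3
Reagents that add atoms: none
Why: Dehydration of an N-aryl formamide to the isocyanide (Ugi's POCl3/amine method) runs by O-phosphorylation and loss of dichlorophosphate below 0 °C, where the hindered benzal bromide and the aryl bromide should persist, and the basic quench protects the acid-labile isocyanide.

Step 4
Reactants: 6 4-bromo-1-(dibromomethyl)-2-isocyanobenzene
Product: 11 2,3,6-tribromo-1H-indole, via dibromo(4-bromo-2-isocyanophenyl)methyllithium 7 (not isolated), via 3,3,6-tribromo-3H-indol-2-yllithium 8 (not isolated), via 2,3,3,6-tetrabromo-3H-indole 9 (not isolated), via lithium 2,3,6-tribromoindol-1-ide 10 (not isolated)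
Conditions: 6 added to LiTMP (1.15 equiv; from TMPH, n-BuLi), THF, −95 → −60 °C; then sat. aq. NH4Cl, −78 °C; Et3N-deactivated silica, dark
Reagents that add atoms: none
Why: Proposed new method: LiTMP should remove the CHBr2 proton of 6 (acidified by two bromines, the aryl ring and the ortho isocyano group) well before it adds to the isocyanide or disturbs the aryl bromide, and the carbanion carbon of carbenoid 7 then attacks the isocyanide carbon to forge C2–C3 and give the imidoyl anion 8. The closest known reaction types are the Ito–Saegusa indole synthesis (ring closure of ortho-lithiomethylphenyl isocyanides) and the base-mediated halogen dance (bromine transfer to a carbanion with an aromatic anion as sink). The one ring formed, the pyrrole ring N1–C2–C3–C3a–C7a, closes in the 5-endo-dig mode, since both atoms of the N≡C unit end up inside it. The C2 carbanion of 8 then takes over a bromine from C3, by direct 1,2-shift or by a relay in which 8 abstracts Br+ from C3 of the tetrabromide 9 (first formed when a little 8 takes bromine from incoming 6), whereby 9 turns into the aromatic indolide 10 and 8 into a new molecule of 9; NH4Cl finally protonates 10 on nitrogen to give 11. No stereocentre arises; the step needs ring closure to beat α-elimination of LiBr from 7 and bromine to migrate rather than be lost, which the temperature of −95 °C, the acceptor held three atoms away and the stability of 10 should ensure. Even a carbene-like (electrophilic) reaction of 7 with the isocyanide carbon would, after return of bromide to C2, converge on the same indolide 10.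

Compound list
1 | 5-bromo-2-methylaniline | Cc1ccc(Br)cc1N | starting material
2 | formic acid | OC=O | starting material
3 | N-(5-bromo-2-methylphenyl)formamide | Cc1ccc(Br)cc1NC=O | intermediate
4 | N-bromosuccinimide | O=C1CCC(=O)N1Br | starting material
5 | N-[5-bromo-2-(dibromomethyl)phenyl]formamide | O=CNc1cc(Br)ccc1C(Br)Br | intermediate
6 | 4-bromo-1-(dibromomethyl)-2-isocyanobenzene | [C-]#[N+]c1cc(Br)ccc1C(Br)Br | intermediate
7 | dibromo(4-bromo-2-isocyanophenyl)methyllithium | [Li]C(Br)(Br)c1ccc(Br)cc1[N+]#[C-] | intermediate
8 | 3,3,6-tribromo-3H-indol-2-yllithium | [Li]C1=Nc2cc(Br)ccc2C1(Br)Br | intermediate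
9 | 2,3,3,6-tetrabromo-3H-indole (bromine relay, catalytic) | BrC1=Nc2cc(Br)ccc2C1(Br)Br | intermediate
10 | lithium 2,3,6-tribromoindol-1-ide | [Li]n1c(Br)c(Br)c2ccc(Br)cc12 | intermediate
11 | 2,3,6-tribromo-1H-indole | Brc1ccc2c(Br)c(Br)[nH]c2c1 | target

Total step count: 4. Longest linear sequence: 4 steps (1 → 3 → 5 → 6 → 11).

Steps most likely to fail

Step 4 (key step). The carbenoid may decompose by α-elimination faster than it closes the ring, or bromine transfer may stop short or scramble into mixtures of lower and higher bromides. The product may also degrade through acid or light during isolation. A thiosulfate wash should return residual relay species to the target, and purification is kept base-buffered and dark. The fallback uses known chemistry only and sets out from formamide 3. Dehydration (POCl3, Et3N, CH2Cl2, 0 °C) should give 4-bromo-2-isocyano-1-methylbenzene F1. Lateral lithiation with LiTMP in THF/diglyme at −78 °C and warming should effect the Ito–Saegusa cyclisation to 6-bromo-1H-indole F2. Two-fold electrophilic bromination (NBS, 2 equiv, DMF, −20 → 0 °C, dark), first at C3 and then at C2, should give the target, so this fallback comes back to the route at 11.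

Step 2. Ionic ring or N-bromination may compete with benzylic hydrogen abstraction, the reaction may stall at the monobromide, or the formamide oxygen may close onto the new benzylic bromide. The fallback sets out from 3 and removes the N–H. Boc2O with catalytic DMAP in MeCN should give tert-butyl N-(5-bromo-2-methylphenyl)-N-formylcarbamate F3, an imide with a deactivated ring and a poorly nucleophilic oxygen. Radical dibromination with NBS as in step 2 should give tert-butyl N-[5-bromo-2-(dibromomethyl)phenyl]-N-formylcarbamate F4. TFA in CH2Cl2 at 0 °C should cleave the Boc group selectively and return to the route at 5, which is dehydrated without delay.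

Step 3. The amine base may strip HBr from the ortho-amido benzal bromide (aza-ortho-quinone methide formation) or substitute at the benzylic carbon before O-phosphorylation, and the isocyanide may hydrate during work-up. The fallback reverses the order of dehydration and bromination and sets out from 3. Dehydration gives 4-bromo-2-isocyano-1-methylbenzene F1, the same compound as in the fallback for step 4. Lateral lithiation (LDA, diglyme, −78 °C) and inverse addition to 1,2-dibromotetrachloroethane should give 4-bromo-1-(bromomethyl)-2-isocyanobenzene F5. A second deprotonation (LiTMP, THF, −95 °C) and bromination with the same donor should give 6, where the route is rejoined. The second bromination is the less precedented part of this fallback.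

Further compounds
F1 | step 4 | 4-bromo-2-isocyano-1-methylbenzene | Cc1ccc(Br)cc1[N+]#[C-]
F2 | step 4 | 6-bromo-1H-indole | Brc1ccc2cc[nH]c2c1
F3 | step 2 | tert-butyl N-(5-bromo-2-methylphenyl)-N-formylcarbamate | Cc1ccc(Br)cc1N(C=O)C(=O)OC(C)(C)C
F4 | step 2 | tert-butyl N-[5-bromo-2-(dibromomethyl)phenyl]-N-formylcarbamate | O=CN(C(=O)OC(C)(C)C)c1cc(Br)ccc1C(Br)Br
F5 | step 3 | 4-bromo-1-(bromomethyl)-2-isocyanobenzene | [C-]#[N+]c1cc(Br)ccc1CBr
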